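**Plan**
- Retrosynthetic cuts: first the thirteen O–benzyl bonds, then the interflavan C4–C8 bond, then ring C of the upper unit across C3–C4 and O1–C2 in one retro-[4+2].
- Enabling feature: in ring A the phenol oxygen O1 on C8a is ortho to the benzylic carbon C4, so O1=C8a–C4a=C4 is a masked 1-oxadiene (o-quinone methide) pushed by the C5 and C7 oxygens. Ring B polarises the C2=C3 alkene so that C3 is its nucleophilic end.
- Forward order: the ring A aldehyde and a (Z)-enol gallate of the ring B styrene are made separately. A three-component acetal/o-quinone methide/hetero-Diels–Alder cascade then closes ring C with the gallate already on O3 and a methoxy leaving group on C4. The C4 cation is joined to C8 of benzylated (−)-epigallocatechin, and hydrogenolysis ends the route.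
- Stereochemistry: C2/C3 cis comes from the Z alkene and their absolute sense from a chiral Brønsted acid, with any antipode purged as a diastereomer after the union. C4 comes from anti attack on the gallate-bridged cation. The lower unit comes from the natural flavanol.

Key step: step 4

Assumption: (−)-epigallocatechin of natural (2R,3R) configuration is bought; the hand of the chiral acid in step 4 is the one that gives the configuration drawn and would be fixed by a pilot run, both hands being available.

Step 1
Reactants: 1 2,4,6-trihydroxybenzaldehyde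
Product: 2 4,6-bis(benzyloxy)-2-hydroxybenzaldehyde
Conditions: BnBr (2.05 equiv), K2CO3 (2.2 equiv), DMF, 0 °C to rt
Reagents that add atoms: benzyl bromide, BrCc1ccccc1
Why: Williamson etherification with two equivalents of halide should alkylate the para hydroxyl and one ortho hydroxyl, while the remaining ortho hydroxyl, hydrogen-bonded to the formyl oxygen, is the least nucleophilic and stays free as the future O1.

Step 2
Reactants: 3 3,4,5-tris(benzyloxy)benzaldehyde
Product: 4 1,2,3-tris(benzyloxy)-5-ethynylbenzene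
Conditions: dimethyl (1-diazo-2-oxopropyl)phosphonate (1.3 equiv), K2CO3 (2 equiv), MeOH/THF, rt
Reagents that add atoms: dimethyl (1-diazo-2-oxopropyl)phosphonate (Ohira–Bestmann reagent), COP(=O)(OC)C(=[N+]=[N-])C(C)=O
Why: Seyferth–Gilbert homologation in the Ohira–Bestmann variant, in which methanolysis gives the diazomethylphosphonate anion that olefinates the aldehyde and, after loss of N2 and a 1,2-hydrogen shift, should give the terminal alkyne without touching the benzyl ethers.

Step 3
Reactants: 4 1,2,3-tris(benzyloxy)-5-ethynylbenzene; 5 3,4,5-tris(benzyloxy)benzoic acid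
Product: 6 (Z)-2-[3,4,5-tris(benzyloxy)phenyl]ethenyl 3,4,5-tris(benzyloxy)benzoate
Conditions: Ru(CH2C(CH3)CH2)2(Ph2P(CH2)4PPh2) (2 mol %), toluene, 65 °C
Reagents that add atoms: none
Why: Ruthenium-catalysed anti-Markovnikov addition of a carboxylic acid to a terminal alkyne, in which the carboxylate attacks the α-carbon of a ruthenium vinylidene and protonolysis should deliver the (Z)-enol ester whose geometry later becomes the 2,3-cis relation.

Step 4
Reactants: 2 4,6-bis(benzyloxy)-2-hydroxybenzaldehyde; 6 (Z)-2-[3,4,5-tris(benzyloxy)phenyl]ethenyl 3,4,5-tris(benzyloxy)benzoate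
Product: 9 (2R,3R)-5,7-bis(benzyloxy)-4-methoxy-2-[3,4,5-tris(benzyloxy)phenyl]-3,4-dihydro-2H-chromen-3-yl 3,4,5-tris(benzyloxy)benzoate as a mixture of C4 epimers, via dimethyl acetal 7 (not isolated), via methoxy o-quinone methide 8 (not isolated)
Conditions: HC(OMe)3 (1.5 equiv), 3,3'-bis(2,4,6-triisopropylphenyl)-1,1'-binaphthyl-2,2'-diyl N-(trifluoromethylsulfonyl)phosphoramide (10 mol %, whichever enantiomer leads to the 2R,3R series), 5 Å molecular sieves, CH2Cl2, −30 to 0 °C, slow addition of 2 to 6 (2.5 equiv, excess recovered); Et3N quench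
Reagents that add atoms: trimethyl orthoformate, COC(OC)OC
Why: Proposed new method: acid-catalysed exchange of 2 with the orthoformate gives acetal 7, which loses methanol to the 4-methoxy o-quinone methide 8 (O1=C8a–C4a=C4, held as a hydrogen-bonded ion pair with the chiral phosphoramide), and 8 adds across the C2=C3 double bond of 6 in an inverse-electron-demand hetero-Diels–Alder reaction that re-aromatises ring A. The closest known reactions are the Lewis-acid three-component coupling of salicylaldehydes, trimethyl orthoformate and styrenes to 4-methoxyflavans and the chiral Brønsted-acid [4+2] of o-quinone methides with unactivated styrenes; new here are the enol-ester dienophile and asymmetric control on an acetal-derived quinone methide. Ring C is closed as a six-membered ring by an intermolecular [4+2] (4π oxadiene plus 2π alkene) that forms C3–C4 and O1–C2 together, C3–C4 running ahead in an asynchronous transition state. At C2 and C3 the cis relation is copied from the Z alkene by suprafacial addition and the absolute sense (2R,3R) is to come from the chiral anion, which must fix both the face of C4 and the endo approach of ring B, whereas C4 is not controlled and need not be, since step 6 erases it. Regioselectivity (C4 to the acyloxy-bearing carbon, O1 to the benzylic carbon) is secured by the para-benzyloxy-donating ring B, which carries the developing positive charge at C2, while the cross-conjugated ester oxygen is only a poor donor toward C3. Chemoselectivity against Friedel–Crafts self-condensation of the phloroglucinol-type ring and retention of the alkene geometry are served by slow addition of 2 into excess 6 at low temperature in a weakly polar solvent, where ring closure by O1 should outrun rotation about C2–C3.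

Step 5
Reactants: 10 (−)-epigallocatechin
Product: 11 (2R,3R)-5,7-bis(benzyloxy)-2-[3,4,5-tris(benzyloxy)phenyl]-3,4-dihydro-2H-chromen-3-ol (penta-O-benzyl-(−)-epigallocatechin)
Conditions: BnBr (5.5 equiv), K2CO3 (6 equiv), DMF, argon, 0 °C to rt
Reagents that add atoms: benzyl bromide, BrCc1ccccc1
Why: Williamson etherification under carbonate should alkylate only the five phenols and leave the secondary C3 alcohol free, and low temperature under argon limits C-benzylation and epimerisation at C2 of this natural flavanol, which supplies both stereocentres of the lower unit.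

Step 6
Reactants: 9 (2R,3R)-5,7-bis(benzyloxy)-4-methoxy-2-[3,4,5-tris(benzyloxy)phenyl]-3,4-dihydro-2H-chromen-3-yl 3,4,5-tris(benzyloxy)benzoate; 11 penta-O-benzyl-(−)-epigallocatechin (3 equiv, excess recovered)
Product: 13 tridecabenzyl ether of the target [upper unit (2R,3R,4R); lower unit (2R,3R); lower C3 hydroxyl free], via flavan-4-yl cation 12 (not isolated)
Conditions: Me3SiOSO2CF3 (0.2 equiv), CH2Cl2, −78 to −40 °C; Et3N quench
Reagents that add atoms: none
Why: Lewis-acid ionisation of the benzylic C4–OMe bond followed by Friedel–Crafts arylation (the flavan-4-yl cation/flavan-3-ol condensation), in which the carbonyl oxygen of the 3-O-galloyl group bridges the α face of cation 12 from either C4 epimer of 9, so that C8 of 11, the most nucleophilic ring D carbon, should attack the β face and set C4 as R (3,4-trans), while any dimer from the (2S,3S) antipode of 9 is a diastereomer that chromatography removes.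

Step 7
Reactants: 13 tridecabenzyl ether of the target
Product: 14 (−)-epigallocatechin 3-O-gallate-(4β→8)-(−)-epigallocatechin (target)
Conditions: H2 (1 atm), Pd(OH)2/C, THF/MeOH/H2O, rt; filtration, lyophilisation
Reagents that add atoms: none
Why: Catalytic hydrogenolysis should cleave the thirteen benzyl ethers under neutral conditions that leave the aryl ester, the C4–C8 bond and all five stereocentres untouched.

**Compound list**
1 | 2,4,6-trihydroxybenzaldehyde | O=Cc1c(O)cc(O)cc1O | starting material
2 | 4,6-bis(benzyloxy)-2-hydroxybenzaldehyde | O=Cc1c(O)cc(OCc2ccccc2)cc1OCc3ccccc3 | intermediate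
3 | 3,4,5-tris(benzyloxy)benzaldehyde | O=Cc1cc(OCc2ccccc2)c(OCc2ccccc2)c(OCc2ccccc2)c1 | starting material
4 | 1,2,3-tris(benzyloxy)-5-ethynylbenzene | C#Cc1cc(OCc2ccccc2)c(OCc2ccccc2)c(OCc2ccccc2)c1 | intermediate
5 | 3,4,5-tris(benzyloxy)benzoic acid | OC(=O)c1cc(OCc2ccccc2)c(OCc2ccccc2)c(OCc2ccccc2)c1 | starting material
6 | (Z)-2-[3,4,5-tris(benzyloxy)phenyl]ethenyl 3,4,5-tris(benzyloxy)benzoate | O=C(O/C=C\c1cc(OCc2ccccc2)c(OCc2ccccc2)c(OCc2ccccc2)c1)c1cc(OCc2ccccc2)c(OCc2ccccc2)c(OCc2ccccc2)c1 | intermediate
7 | 3,5-bis(benzyloxy)-2-(dimethoxymethyl)phenol | COC(OC)c1c(O)cc(OCc2ccccc2)cc1OCc3ccccc3 | intermediate (not isolated)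
8 | 3,5-bis(benzyloxy)-6-(methoxymethylidene)cyclohexa-2,4-dien-1-one | COC=C1C(=O)C=C(OCc2ccccc2)C=C1OCc3ccccc3 | intermediate (not isolated)
9 | (2R,3R)-5,7-bis(benzyloxy)-4-methoxy-2-[3,4,5-tris(benzyloxy)phenyl]-3,4-dihydro-2H-chromen-3-yl 3,4,5-tris(benzyloxy)benzoate, both C4 epimers | O=C(O[C@@H]1C(OC)c2c(OCc3ccccc3)cc(OCc3ccccc3)cc2O[C@@H]1c1cc(OCc2ccccc2)c(OCc2ccccc2)c(OCc2ccccc2)c1)c1cc(OCc2ccccc2)c(OCc2ccccc2)c(OCc2ccccc2)c1 | intermediate
10 | (−)-epigallocatechin, (2R,3R) | Oc1cc(O)c2c(c1)O[C@H](c1cc(O)c(O)c(O)c1)[C@H](O)C2 | starting material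
11 | (2R,3R)-5,7-bis(benzyloxy)-2-[3,4,5-tris(benzyloxy)phenyl]-3,4-dihydro-2H-chromen-3-ol | O(Cc1ccccc1)c1cc(OCc3ccccc3)c2c(c1)O[C@H](c1cc(OCc3ccccc3)c(OCc3ccccc3)c(OCc3ccccc3)c1)[C@H](O)C2 | intermediate
12 | (2R,3R)-flavan-4-yl cation of 9 as its triflate, drawn open; in solution bridged on the α face by the gallate carbonyl | O=C(O[C@@H]1[CH+]c2c(OCc3ccccc3)cc(OCc3ccccc3)cc2O[C@@H]1c1cc(OCc2ccccc2)c(OCc2ccccc2)c(OCc2ccccc2)c1)c1cc(OCc2ccccc2)c(OCc2ccccc2)c(OCc2ccccc2)c1.[O-]S(=O)(=O)C(F)(F)F | intermediate (not isolated)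
13 | (2R,3R,4R)-5,7-bis(benzyloxy)-4-{(2R,3R)-5,7-bis(benzyloxy)-3-hydroxy-2-[3,4,5-tris(benzyloxy)phenyl]-3,4-dihydro-2H-chromen-8-yl}-2-[3,4,5-tris(benzyloxy)phenyl]-3,4-dihydro-2H-chromen-3-yl 3,4,5-tris(benzyloxy)benzoate | O=C(O[C@@H]1[C@@H](c2c(OCc4ccccc4)cc(OCc4ccccc4)c3c2O[C@H](c2cc(OCc4ccccc4)c(OCc4ccccc4)c(OCc4ccccc4)c2)[C@H](O)C3)c2c(OCc4ccccc4)cc(OCc4ccccc4)cc2O[C@@H]1c1cc(OCc4ccccc4)c(OCc4ccccc4)c(OCc4ccccc4)c1)c1cc(OCc4ccccc4)c(OCc4ccccc4)c(OCc4ccccc4)c1 | intermediate
14 | (2R,3R,4R)-5,7-dihydroxy-4-[(2R,3R)-3,5,7-trihydroxy-2-(3,4,5-trihydroxyphenyl)-3,4-dihydro-2H-chromen-8-yl]-2-(3,4,5-trihydroxyphenyl)-3,4-dihydro-2H-chromen-3-yl 3,4,5-trihydroxybenzoate | O=C(O[C@@H]1[C@@H](c2c(O)cc(O)c3c2O[C@H](c2cc(O)c(O)c(O)c2)[C@H](O)C3)c2c(O)cc(O)cc2O[C@@H]1c1cc(O)c(O)c(O)c1)c1cc(O)c(O)c(O)c1 | target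

**Totals**
Total step count: 7. Longest linear sequence: 5 steps (steps 2, 3, 4, 6, 7).

**Steps most likely to fail**

1. Step 4 (bears the label). Four things may go wrong:
   - addition in a stepwise mode with rotation about C2–C3, which loses the cis relation;
   - weak endo or facial control by the chiral anion;
   - attack with the opposite regiochemistry;
   - Friedel–Crafts oligomerisation of the quinone methide, or methanolysis of the enol ester.

   Fallback by known chemistry, setting out from 11 (with 5 as acyl donor) and coming back at 9. Compound 11 would be oxidised at C4 with 2,3-dichloro-5,6-dicyano-1,4-benzoquinone in CH2Cl2/MeOH. Methanol captures the ring A quinone methide cation trans to the C3 hydroxyl to give (2R,3R,4S)-5,7-bis(benzyloxy)-4-methoxy-2-[3,4,5-tris(benzyloxy)phenyl]-3,4-dihydro-2H-chromen-3-ol F1. Steglich esterification of the C3 hydroxyl of F1 with acid 5 (dicyclohexylcarbodiimide, 4-(dimethylamino)pyridine, CH2Cl2) would then give 9 as its single 4S epimer, with C2 and C3 taken from the natural flavanol.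

2. Step 6. The cation may be captured by ring A of a second molecule of 9 or of product 13, giving oligomers, or attack may leak to C6 of 11.

   Fallback with a blocking group, setting out from 9 and coming back at 14. N-Bromosuccinimide (CH2Cl2, −20 °C) would brominate the most nucleophilic position of the upper ring A to give the 8-bromo derivative of 9 F2, whose cation can no longer be intercepted through that carbon. Condensation of F2 with 11 (BF3·OEt2, CH2Cl2, −78 °C) would give the 8-bromo derivative of 13 F3. Hydrogenolysis of F3 (H2, Pd(OH)2/C, Et3N, THF/MeOH) would remove the bromine together with the thirteen benzyl groups and give 14 directly.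

3. Step 3. Markovnikov addition or erosion of the Z geometry would pass straight into the 2,3 relation of the upper unit.

   Fallback through a boron intermediate, setting out from 4 and coming back at 6. Rhodium-catalysed trans-hydroboration of 4 with pinacolborane ([RhCl(C8H12)]2, P(CH(CH3)2)3, Et3N, cyclohexane, rt) would give (Z)-2-{2-[3,4,5-tris(benzyloxy)phenyl]ethenyl}-4,4,5,5-tetramethyl-1,3,2-dioxaborolane F4. KHF2 in MeOH/H2O would convert F4 into potassium (Z)-trifluoro{2-[3,4,5-tris(benzyloxy)phenyl]ethenyl}borate F5. Oxidative copper coupling of Chan–Lam type between F5 and acid 5 (CuBr, 4-(dimethylamino)pyridine, O2, 4 Å molecular sieves, CH2Cl2, rt) would form the C–O bond with retention of alkene geometry and give 6.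

**Further compounds**
F1 | step 4 | (2R,3R,4S)-5,7-bis(benzyloxy)-4-methoxy-2-[3,4,5-tris(benzyloxy)phenyl]-3,4-dihydro-2H-chromen-3-ol | O(Cc1ccccc1)c1cc(OCc3ccccc3)c2c(c1)O[C@H](c1cc(OCc3ccccc3)c(OCc3ccccc3)c(OCc3ccccc3)c1)[C@H](O)[C@H]2OC
F2 | step 6 | (2R,3R)-5,7-bis(benzyloxy)-8-bromo-4-methoxy-2-[3,4,5-tris(benzyloxy)phenyl]-3,4-dihydro-2H-chromen-3-yl 3,4,5-tris(benzyloxy)benzoate, both C4 epimers | O=C(O[C@@H]1C(OC)c2c(OCc3ccccc3)cc(OCc3ccccc3)c(Br)c2O[C@@H]1c1cc(OCc2ccccc2)c(OCc2ccccc2)c(OCc2ccccc2)c1)c1cc(OCc2ccccc2)c(OCc2ccccc2)c(OCc2ccccc2)c1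
F3 | step 6 | 8-bromo derivative of 13 (bromine on C8 of the upper ring A; upper unit 2R,3R,4S; lower unit 2R,3R) | O=C(O[C@@H]1[C@@H](c2c(OCc4ccccc4)cc(OCc4ccccc4)c3c2O[C@H](c2cc(OCc4ccccc4)c(OCc4ccccc4)c(OCc4ccccc4)c2)[C@H](O)C3)c2c(OCc4ccccc4)cc(OCc4ccccc4)c(Br)c2O[C@@H]1c1cc(OCc4ccccc4)c(OCc4ccccc4)c(OCc4ccccc4)c1)c1cc(OCc4ccccc4)c(OCc4ccccc4)c(OCc4ccccc4)c1
F4 | step 3 | (Z)-2-{2-[3,4,5-tris(benzyloxy)phenyl]ethenyl}-4,4,5,5-tetramethyl-1,3,2-dioxaborolane | CC1(C)OB(/C=C\c2cc(OCc3ccccc3)c(OCc3ccccc3)c(OCc3ccccc3)c2)OC1(C)C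
F5 | step 3 | potassium (Z)-trifluoro{2-[3,4,5-tris(benzyloxy)phenyl]ethenyl}borate | [K+].F[B-](F)(F)/C=C\c1cc(OCc2ccccc2)c(OCc2ccccc2)c(OCc2ccccc2)c1
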